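**Retrosynthetic overview**
1. Feature: C4' of ring F is bonded to C4a' of ring D and to C6 of ring A. Both rings are 2,3,4-trioxygenated phenyl groups joined next to an outer oxygen (O1'/O8'/O7' on ring D, O7/O8/O1 on ring A), so C4' is traced back to a prochiral methine carrying two identical aryl groups.
2. Ring F: O1'–C2' is cut to a C2'–C3' cis-epoxide. One of the two ortho-phenols opens it at benzylic C2', and the aryl group left over is ring A with O7–H free.
3. The epoxide comes from catalyst-controlled epoxidation of the achiral (Z)-alkene. The alkene comes from an alkyne made by alkynylation (C4'–C3') of a symmetrical benzhydrol, itself made from pyrogallol and 2,3,4-trihydroxybenzoic acid through the benzophenone.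
4. Ring C: O1–C2 is cut to a second cis-epoxide and C4–C3 to an aldehyde on C4a plus the ring B alkyne. C4a is reached by bromination para to O7–H, and O8a is freed by chelation to the aldehyde. A flavonol hydrogenation was set aside because nothing would choose its face.
5. Order of ring formation: rings A and D (bought as pyrogallol units) and ring E, then ring F, then ring B is attached and ring C closed. Hydrogenolysis of eight benzyl ethers ends the route.

Key step: step 11

Remark on labels: unprimed atoms O1 to C8a belong to rings A/C with ring B on C2, and primed atoms belong to rings D/F with ring E on C2'. Bn = benzyl, TBS = tert-butyldimethylsilyl, CSA = camphor-10-sulfonic acid, NMO = N-methylmorpholine N-oxide. "DFE unit" = (2'R,3'R)-3',7',8'-tris(benzyloxy)-2'-[3,4-bis(benzyloxy)phenyl]chroman-4'-yl, bonded through C4' with ring A trans to O3' as in the key-step product.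
Assumption: the sense of induction in steps 9 and 18 is taken over from the closest simple substrates (cis-β-methylstyrene and indene; benzaldehyde), and both chiral ligands are sold as either antipode.

Step 1
Reactants: 1 pyrogallol; 2 2,3,4-trihydroxybenzoic acid
Product: 3 bis(2,3,4-trihydroxyphenyl)methanone
Conditions: ZnCl2, POCl3, 65 °C; then ice/H2O
Reagents that add atoms: none
Why: Nencki-type Friedel–Crafts acylation attacks pyrogallol at C4, next to an outer hydroxyl, as in the classical preparations of gallacetophenone and of polyhydroxybenzophenones, and a benzophenone that lacks a 6-hydroxyl does not go on to the xanthone at this temperature.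

Step 2
Reactants: 3 bis(2,3,4-trihydroxyphenyl)methanone
Product: 4 bis[3,4-bis(benzyloxy)-2-hydroxyphenyl]methanone
Conditions: BnBr (4.1 equiv), K2CO3 (4.2 equiv), DMF, 25 °C
Reagents that add atoms: benzyl bromide, BrCc1ccccc1
Why: Williamson etherification takes the four free 3- and 4-hydroxyls, while the two 2-hydroxyls are held in hydrogen bonds to the carbonyl group and stay behind, the selectivity known from gallacetophenone and from 2,2',4,4'-tetrahydroxybenzophenone.

Step 3
Reactants: 4 bis[3,4-bis(benzyloxy)-2-hydroxyphenyl]methanone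
Product: 5 bis[3,4-bis(benzyloxy)-2-hydroxyphenyl]methanol
Conditions: NaBH4, THF/EtOH, 0 °C; pH 7 phosphate work-up, used crude
Reagents that add atoms: none
Why: Borohydride reduction of an o-hydroxybenzophenone stops at the benzhydrol at low temperature, and a neutral work-up keeps this easily ionised triol from losing water before the next step.

Step 4
Reactants: 6 3,4-bis(benzyloxy)benzaldehyde
Product: 7 1,2-bis(benzyloxy)-4-ethynylbenzene
Conditions: dimethyl (1-diazo-2-oxopropyl)phosphonate, K2CO3, MeOH/THF, 25 °C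
Reagents that add atoms: dimethyl (1-diazo-2-oxopropyl)phosphonate, COP(=O)(OC)C(=[N+]=[N-])C(C)=O
Why: Seyferth–Gilbert homologation in the Ohira–Bestmann variant turns a non-enolisable aromatic aldehyde into the terminal alkyne under conditions that leave benzyl ethers alone.

Step 5
Reactants: 7 1,2-bis(benzyloxy)-4-ethynylbenzene
Product: 10 potassium {[3,4-bis(benzyloxy)phenyl]ethynyl}trifluoroborate, via lithium acetylide 8 (not isolated), via lithium alkynyltrimethoxyborate 9 (not isolated)
Conditions: n-BuLi, THF, −78 °C; B(OMe)3, −78 → −20 °C; aq KHF2, 0 °C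
Reagents that add atoms: trimethyl borate, COB(OC)OC; potassium hydrogen difluoride, [K+].[F-].F
Why: Deprotonation, borylation of the acetylide and fluoride exchange with KHF2 is the standard route to crystalline, storable potassium alkynyltrifluoroborates.

Step 6
Reactants: 5 bis[3,4-bis(benzyloxy)-2-hydroxyphenyl]methanol; 10 potassium {[3,4-bis(benzyloxy)phenyl]ethynyl}trifluoroborate
Product: 11 6,6'-{3-[3,4-bis(benzyloxy)phenyl]prop-2-yne-1,1-diyl}bis[2,3-bis(benzyloxy)phenol]
Conditions: HBF4·OEt2 (15 mol %), MeCN/CH2Cl2, 0 °C, short contact time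
Reagents that add atoms: none
Why: The acid ionises the benzhydrol, whose cation is the O-protonated o-quinone methide stabilised by two ortho-hydroxyl and two para-benzyloxy groups, and the alkynyltrifluoroborate transfers its alkynyl group to the methine carbon in the known Brønsted-acid-catalysed SN1 alkynylation of benzhydryl alcohols, which makes the C4'–C3' bond.

Step 7
Reactants: 11 alkyne bisphenol
Product: 12 bis-TBS ether of 11
Conditions: TBSCl, imidazole, DMF, 40 °C
Reagents that add atoms: tert-butyldimethylsilyl chloride, CC(C)(C)[Si](C)(C)Cl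
Why: Silylation of both phenols masks them against the oxidant of step 9 with a group that fluoride later removes without acid or strong base.

Step 8
Reactants: 12 bis-TBS alkyne
Product: 13 (Z)-1,1-bis[3,4-bis(benzyloxy)-2-(TBS-oxy)phenyl]-3-[3,4-bis(benzyloxy)phenyl]prop-2-ene
Conditions: H2 (1 atm), Pd/CaCO3 poisoned with Pb(OAc)2, quinoline, EtOAc, 25 °C
Reagents that add atoms: none
Why: Lindlar semi-hydrogenation adds hydrogen syn to the aryl alkyne and gives the (Z)-alkene, and the poisoned catalyst does not cleave benzyl ethers.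

Step 9
Reactants: 13 (Z)-alkene
Product: 14 (2'S,3'R)-cis-epoxide of 13 (bis-TBS ether)
Conditions: (S,S)-[N,N'-bis(3,5-di-tert-butylsalicylidene)cyclohexane-1,2-diaminato]MnCl (8 mol %), NMO (5 equiv), mCPBA (2 equiv), CH2Cl2, −78 °C
Reagents that add atoms: 3-chloroperoxybenzoic acid, OOC(=O)c1cccc(Cl)c1
Why: Jacobsen–Katsuki epoxidation is at its best with cis-alkenes conjugated to one aryl group, the (S,S)-catalyst should deliver oxygen to the face that makes the benzylic carbon S as it does with cis-β-methylstyrene and indene, which sets C2' (S) and C3' (R), and the low-temperature mCPBA/NMO protocol shortens the life of the radical intermediate that would leak to the trans-epoxide.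

Step 10
Reactants: 14 cis-epoxide bis-TBS ether
Product: 15 6,6'-({(2R,3S)-3-[3,4-bis(benzyloxy)phenyl]oxiran-2-yl}methylene)bis[2,3-bis(benzyloxy)phenol], that is the (2'S,3'R)-cis-epoxide bisphenol
Conditions: TBAF/AcOH (1:1, 2.2 equiv), THF, −20 °C; cold neutral work-up, used at once
Reagents that add atoms: none
Why: Fluoride cleaves aryl silyl ethers within minutes at low temperature, and the acetic acid buffer keeps the phenols protonated so that no phenoxide can open the epoxide in the 5-exo sense at C3'.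

Step 11
Reactants: 15 (2'S,3'R)-cis-epoxide bisphenol
Product: 16 (2'R,3'R,4'S)-7',8'-bis(benzyloxy)-2'-[3,4-bis(benzyloxy)phenyl]-4'-[3,4-bis(benzyloxy)-2-hydroxyphenyl]chroman-3'-ol (2',3'-cis-3',4'-trans; the 4'-aryl group is ring A with O7–H free)
Conditions: CSA (10 mol %), 4 Å MS, CH2Cl2 (0.005 M), −40 °C
Reagents that add atoms: none
Why: Proposed new method: the sulfonic acid activates the epoxide oxygen, the C2'–O bond is loosened because C2' is benzylic to the dialkoxyphenyl ring E, and an ortho-phenol attacks C2' from the rear, which forms O1'–C2' and closes ring F in the 6-endo-tet mode, while 5-exo attack at C3' finds a carbon that is neither activated nor accessible next to the bis-aryl methine. The closest known reactions are the acid-catalysed 6-endo closure of o-(3-aryloxiran-2-ylmethyl)phenols to flavan-3-ols and group-selective cyclisations of bis-aryl methines; what has not been shown is an epoxide that picks one of two diastereotopic phenols on one prochiral carbon. C2' is controlled by inversion (S in 15, R in 16), so that the cis-epoxide places ring E cis to O3', and C3' keeps its C–O bond and hence its configuration. C4' is controlled by the choice of aryl group: strain with the cis-disposed ring E holds C4'–H beside C2', one aryl group then stands on the face of the epoxide oxygen and the other behind the C2'–O bond, only the latter can reach the rear lobe, and in the resulting half-chair the spectator aryl group is pseudo-equatorial and trans to O3'. Closure by the other phenol would need an aryl group in the place of that hydrogen, syn-axial to ring E, so the group selectivity that the step needs rests on this strain difference, and the catalyst-set epoxide thereby passes its configuration on to all three stereocentres of ring F. Low temperature, a non-polar solvent and a catalytic amount of acid are chosen to keep the opening concerted rather than ionic, and high dilution to shut out intermolecular opening.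

Step 12
Reactants: 16 key-step product
Product: 17 C4a-bromide of 16 (the 4'-aryl group is 5-bromo-3,4-bis(benzyloxy)-2-hydroxyphenyl; stereocentres as in 16)
Conditions: NBS (1.0 equiv), CH2Cl2, −78 → −30 °C
Reagents that add atoms: N-bromosuccinimide, O=C1CCC(=O)N1Br
Why: Electrophilic aromatic bromination is steered by the only free phenol, whose ortho positions C6 and C8 are occupied, to the para position C4a, and the aryl ether rings D and E react more slowly with NBS at low temperature.

Step 13
Reactants: 17 bromophenol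
Product: 18 1-bromo-2,3,4-tris(benzyloxy)-5-(DFE unit)benzene (O7- and O3'-benzyl ether of 17)
Conditions: NaH, BnBr, Bu4NI (cat.), DMF, 0 → 25 °C
Reagents that add atoms: benzyl bromide, BrCc1ccccc1
Why: Williamson benzylation of the phenoxide and of the C3' alkoxide puts every oxygen under the same hydrogenolysable group and removes all acidic protons before the lithiation.

Step 14
Reactants: 18 aryl bromide
Product: 20 2,3,4-tris(benzyloxy)-5-(DFE unit)benzaldehyde, via aryllithium 19 (not isolated)
Conditions: n-BuLi, THF, −78 °C; DMF, −78 → 0 °C; H2O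
Reagents that add atoms: N,N-dimethylformamide, CN(C)C=O
Why: Bromine–lithium exchange is faster than any deprotonation at −78 °C and the aryllithium is formylated by DMF (Bouveault aldehyde synthesis), which installs C4 on C4a.

Step 15
Reactants: 20 tris(benzyloxy)benzaldehyde
Product: 21 3,4-bis(benzyloxy)-2-hydroxy-5-(DFE unit)benzaldehyde (O8a–H free)
Conditions: MgBr2·OEt2 (3 equiv), toluene/Et2O, 70 °C; aqueous work-up
Reagents that add atoms: none
Why: MgBr2 chelates between the aldehyde oxygen and the only ortho benzyloxy group, O8a, and bromide removes that benzyl group alone, the known chelation-controlled ortho-debenzylation of aromatic carbonyl compounds.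

Step 16
Reactants: 21 salicylaldehyde
Product: 22 3,4-bis(benzyloxy)-2-(TBS-oxy)-5-(DFE unit)benzaldehyde
Conditions: TBSCl, imidazole, DMF, 25 °C
Reagents that add atoms: tert-butyldimethylsilyl chloride, CC(C)(C)[Si](C)(C)Cl
Why: Silylation blocks the acidic salicylaldehyde hydroxyl for the zinc and titanium reagents and again leaves a group that fluoride can take off in the presence of an epoxide.

Step 17
Reactants: 23 4-(benzyloxy)benzaldehyde
Product: 24 1-(benzyloxy)-4-ethynylbenzene
Conditions: dimethyl (1-diazo-2-oxopropyl)phosphonate, K2CO3, MeOH/THF, 25 °C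
Reagents that add atoms: dimethyl (1-diazo-2-oxopropyl)phosphonate, COP(=O)(OC)C(=[N+]=[N-])C(C)=O
Why: The Ohira–Bestmann variant of the Seyferth–Gilbert homologation gives the ring B alkyne from the aromatic aldehyde in one operation.

Step 18
Reactants: 22 silyloxy aldehyde; 24 1-(benzyloxy)-4-ethynylbenzene
Product: 26 (4R)-propargylic alcohol 1-[3,4-bis(benzyloxy)-2-(TBS-oxy)-5-(DFE unit)phenyl]-3-[4-(benzyloxy)phenyl]prop-2-yn-1-ol, via alkynyl(ethyl)zinc 25 (not isolated)
Conditions: 24 (3 equiv), Et2Zn (3 equiv), toluene, 110 °C; then (R)-BINOL (20 mol %), Ti(OiPr)4 (50 mol %), CH2Cl2, 25 °C; then 22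
Reagents that add atoms: none
Why: BINOL–titanium-catalysed addition of an alkynylzinc to an aromatic aldehyde makes the C4–C3 bond, and (R)-BINOL should direct the alkynyl group to the Re face as with simple benzaldehydes, which gives the (4R)-carbinol that serves only to steer step 20.

Step 19
Reactants: 26 propargylic alcohol
Product: 27 (4R,Z)-allylic alcohol
Conditions: H2 (1 atm), Pd/CaCO3 poisoned with Pb(OAc)2, quinoline, EtOAc, 25 °C
Reagents that add atoms: none
Why: Lindlar semi-hydrogenation gives the (Z)-alkene by syn addition and touches neither the benzyl ethers nor the benzylic carbinol.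

Step 20
Reactants: 27 (Z)-allylic alcohol
Product: 28 threo cis-epoxy alcohol (2S,3R,4S)
Conditions: mCPBA, CH2Cl2/aq phosphate buffer (pH 8), 0 °C
Reagents that add atoms: 3-chloroperoxybenzoic acid, OOC(=O)c1cccc(Cl)c1
Why: In this (Z)-allylic alcohol allylic 1,3-strain holds C4–H in the alkene plane next to ring B, so that the hydroxyl-directed peracid epoxidation (Henbest effect) attacks the face that carries the hydroxyl and is remote from ring A and gives the threo cis-epoxy alcohol, which sets C2 (S) and C3 (R).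

Step 21
Reactants: 28 threo cis-epoxy alcohol
Product: 29 cis-epoxy ketone (2S,3S)
Conditions: n-Pr4N[RuO4] (5 mol %), NMO (1.5 equiv), 4 Å MS, CH2Cl2, 0 → 25 °C
Reagents that add atoms: none
Why: Ley–Griffith oxidation works under neutral conditions, spares the acid-labile aryl epoxide and removes the C4 stereocentre whose threo relation to C3 is the wrong one for the target.

Step 22
Reactants: 29 cis-epoxy ketone
Product: 30 erythro cis-epoxy alcohol (2S,3R,4R)
Conditions: Zn(BH4)2, Et2O/CH2Cl2, −78 → −30 °C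
Reagents that add atoms: none
Why: Zn(BH4)2 chelates the ketone and the epoxide oxygen and delivers hydride from the side of C3–H, away from C2 and its cis-aryl group, the known erythro-selective reduction of α,β-epoxy ketones, which sets C4 (R) with O4 and O3 in the relation that becomes 3,4-cis.

Step 23
Reactants: 30 erythro cis-epoxy alcohol
Product: 32 octabenzyl ether of the target (2R,3R,4R)-all-cis flavan-3,4-diol, via epoxy alcohol phenol 31 (not isolated)
Conditions: TBAF/AcOH (1:1), THF, 0 °C; neutral work-up; crude 31, CSA (10 mol %), CH2Cl2, −40 → −10 °C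
Reagents that add atoms: none
Why: After buffered fluoride release of O8a–H the acid-catalysed 6-endo-tet opening of the aryl epoxide by the ortho-phenol, the known flavan-3-ol ring closure, forms O1–C2 with inversion at the benzylic C2 (S to R), so that the cis-epoxide gives ring B cis to O3, and the strained epoxide is activated far faster than the C4 carbinol.

Step 24
Reactants: 32 octabenzyl ether
Product: 33 CNP0174688.1 (target)
Conditions: H2 (1 atm), Pd(OH)2/C, THF/MeOH, 25 °C, stopped at the end of uptake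
Reagents that add atoms: none
Why: Hydrogenolysis over Pd(OH)2/C cleaves the seven aryl benzyl ethers and the C3' alkyl benzyl ether under neutral conditions, under which the cyclic benzylic C2–O1 and C2'–O1' bonds and the secondary benzylic C4–OH react more slowly.

**Compound list**
1 | pyrogallol | Oc1cccc(O)c1O | starting material
2 | 2,3,4-trihydroxybenzoic acid | OC(=O)c1ccc(O)c(O)c1O | starting material
3 | bis(2,3,4-trihydroxyphenyl)methanone | O=C(c1ccc(O)c(O)c1O)c1ccc(O)c(O)c1O | intermediate
4 | bis[3,4-bis(benzyloxy)-2-hydroxyphenyl]methanone | O=C(c1ccc(OCc2ccccc2)c(OCc2ccccc2)c1O)c1ccc(OCc2ccccc2)c(OCc2ccccc2)c1O | intermediate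
5 | bis[3,4-bis(benzyloxy)-2-hydroxyphenyl]methanol | OC(c1ccc(OCc2ccccc2)c(OCc2ccccc2)c1O)c1ccc(OCc2ccccc2)c(OCc2ccccc2)c1O | intermediate
6 | 3,4-bis(benzyloxy)benzaldehyde | O=Cc1ccc(OCc2ccccc2)c(OCc2ccccc2)c1 | starting material
7 | 1,2-bis(benzyloxy)-4-ethynylbenzene | C#Cc1ccc(OCc2ccccc2)c(OCc2ccccc2)c1 | intermediate
8 | lithium acetylide of 7 (not isolated) | [Li]C#Cc1ccc(OCc2ccccc2)c(OCc2ccccc2)c1 | intermediate
9 | lithium {[3,4-bis(benzyloxy)phenyl]ethynyl}trimethoxyborate (not isolated) | [Li+].CO[B-](OC)(OC)C#Cc1ccc(OCc2ccccc2)c(OCc2ccccc2)c1 | intermediate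
10 | potassium {[3,4-bis(benzyloxy)phenyl]ethynyl}trifluoroborate | [K+].F[B-](F)(F)C#Cc1ccc(OCc2ccccc2)c(OCc2ccccc2)c1 | intermediate
11 | 6,6'-{3-[3,4-bis(benzyloxy)phenyl]prop-2-yne-1,1-diyl}bis[2,3-bis(benzyloxy)phenol] | Oc1c(OCc6ccccc6)c(OCc6ccccc6)ccc1C(C#Cc4ccc(OCc6ccccc6)c(OCc6ccccc6)c4)c2ccc(OCc6ccccc6)c(OCc6ccccc6)c2O | intermediate
12 | bis-TBS ether of 11 | CC(C)(C)[Si](C)(C)Oc1c(OCc6ccccc6)c(OCc6ccccc6)ccc1C(C#Cc4ccc(OCc6ccccc6)c(OCc6ccccc6)c4)c2ccc(OCc6ccccc6)c(OCc6ccccc6)c2O[Si](C)(C)C(C)(C)C | intermediate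
13 | (Z)-1,1-bis[3,4-bis(benzyloxy)-2-(TBS-oxy)phenyl]-3-[3,4-bis(benzyloxy)phenyl]prop-2-ene | CC(C)(C)[Si](C)(C)Oc1c(OCc6ccccc6)c(OCc6ccccc6)ccc1C(c2ccc(OCc6ccccc6)c(OCc6ccccc6)c2O[Si](C)(C)C(C)(C)C)/C=C\c4ccc(OCc6ccccc6)c(OCc6ccccc6)c4 | intermediate
14 | (2'S,3'R)-cis-epoxide of 13 | CC(C)(C)[Si](C)(C)Oc1c(OCc6ccccc6)c(OCc6ccccc6)ccc1C(c2ccc(OCc6ccccc6)c(OCc6ccccc6)c2O[Si](C)(C)C(C)(C)C)[C@H]9O[C@H]9c4ccc(OCc6ccccc6)c(OCc6ccccc6)c4 | intermediate
15 | (2'S,3'R)-cis-epoxide bisphenol, key-step precursor | Oc1c(OCc6ccccc6)c(OCc6ccccc6)ccc1C(c2ccc(OCc6ccccc6)c(OCc6ccccc6)c2O)[C@H]9O[C@H]9c4ccc(OCc6ccccc6)c(OCc6ccccc6)c4 | intermediate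
16 | (2'R,3'R,4'S)-4'-aryl flavan-3'-ol, 2',3'-cis-3',4'-trans, ring A with O7–H free, key-step product | Oc3c(OCc6ccccc6)c(OCc6ccccc6)ccc3[C@H]4c5ccc(OCc6ccccc6)c(OCc6ccccc6)c5O[C@H](c5ccc(OCc6ccccc6)c(OCc6ccccc6)c5)[C@@H]4O | intermediate
17 | C4a-bromide of 16 (2'R,3'R,4'S) | Oc3c(OCc6ccccc6)c(OCc6ccccc6)c(Br)cc3[C@H]4c5ccc(OCc6ccccc6)c(OCc6ccccc6)c5O[C@H](c5ccc(OCc6ccccc6)c(OCc6ccccc6)c5)[C@@H]4O | intermediate
18 | 1-bromo-2,3,4-tris(benzyloxy)-5-(DFE unit)benzene (C4' formally R from here to 32 because O7-benzylation reverses the ranking of rings A and D; geometry unchanged) | c1ccccc1COc3c(OCc6ccccc6)c(OCc6ccccc6)c(Br)cc3[C@H]4c5ccc(OCc6ccccc6)c(OCc6ccccc6)c5O[C@H](c5ccc(OCc6ccccc6)c(OCc6ccccc6)c5)[C@@H]4OCc6ccccc6 | intermediate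
19 | C4a-aryllithium from 18 (not isolated) | c1ccccc1COc3c(OCc6ccccc6)c(OCc6ccccc6)c([Li])cc3[C@H]4c5ccc(OCc6ccccc6)c(OCc6ccccc6)c5O[C@H](c5ccc(OCc6ccccc6)c(OCc6ccccc6)c5)[C@@H]4OCc6ccccc6 | intermediate
20 | 2,3,4-tris(benzyloxy)-5-(DFE unit)benzaldehyde | c1ccccc1COc3c(OCc6ccccc6)c(OCc6ccccc6)c(C=O)cc3[C@H]4c5ccc(OCc6ccccc6)c(OCc6ccccc6)c5O[C@H](c5ccc(OCc6ccccc6)c(OCc6ccccc6)c5)[C@@H]4OCc6ccccc6 | intermediate
21 | 3,4-bis(benzyloxy)-2-hydroxy-5-(DFE unit)benzaldehyde | c1ccccc1COc3c(OCc6ccccc6)c(O)c(C=O)cc3[C@H]4c5ccc(OCc6ccccc6)c(OCc6ccccc6)c5O[C@H](c5ccc(OCc6ccccc6)c(OCc6ccccc6)c5)[C@@H]4OCc6ccccc6 | intermediate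
22 | 3,4-bis(benzyloxy)-2-(TBS-oxy)-5-(DFE unit)benzaldehyde | c1ccccc1COc3c(OCc6ccccc6)c(O[Si](C)(C)C(C)(C)C)c(C=O)cc3[C@H]4c5ccc(OCc6ccccc6)c(OCc6ccccc6)c5O[C@H](c5ccc(OCc6ccccc6)c(OCc6ccccc6)c5)[C@@H]4OCc6ccccc6 | intermediate
23 | 4-(benzyloxy)benzaldehyde | O=Cc1ccc(OCc2ccccc2)cc1 | starting material
24 | 1-(benzyloxy)-4-ethynylbenzene | C#Cc1ccc(OCc2ccccc2)cc1 | intermediate
25 | ethyl{[4-(benzyloxy)phenyl]ethynyl}zinc (not isolated) | CC[Zn]C#Cc1ccc(OCc2ccccc2)cc1 | intermediate
26 | (4R)-propargylic alcohol | c1ccccc1COc3c(OCc6ccccc6)c(O[Si](C)(C)C(C)(C)C)c([C@H](O)C#Cc7ccc(OCc6ccccc6)cc7)cc3[C@H]4c5ccc(OCc6ccccc6)c(OCc6ccccc6)c5O[C@H](c5ccc(OCc6ccccc6)c(OCc6ccccc6)c5)[C@@H]4OCc6ccccc6 | intermediate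
27 | (4R,Z)-allylic alcohol | c1ccccc1COc3c(OCc6ccccc6)c(O[Si](C)(C)C(C)(C)C)c([C@H](O)/C=C\c7ccc(OCc6ccccc6)cc7)cc3[C@H]4c5ccc(OCc6ccccc6)c(OCc6ccccc6)c5O[C@H](c5ccc(OCc6ccccc6)c(OCc6ccccc6)c5)[C@@H]4OCc6ccccc6 | intermediate
28 | threo cis-epoxy alcohol (2S,3R,4S) | c1ccccc1COc3c(OCc6ccccc6)c(O[Si](C)(C)C(C)(C)C)c([C@H](O)[C@H]8O[C@H]8c7ccc(OCc6ccccc6)cc7)cc3[C@H]4c5ccc(OCc6ccccc6)c(OCc6ccccc6)c5O[C@H](c5ccc(OCc6ccccc6)c(OCc6ccccc6)c5)[C@@H]4OCc6ccccc6 | intermediate
29 | cis-epoxy ketone (2S,3S) | c1ccccc1COc3c(OCc6ccccc6)c(O[Si](C)(C)C(C)(C)C)c(C(=O)[C@H]8O[C@H]8c7ccc(OCc6ccccc6)cc7)cc3[C@H]4c5ccc(OCc6ccccc6)c(OCc6ccccc6)c5O[C@H](c5ccc(OCc6ccccc6)c(OCc6ccccc6)c5)[C@@H]4OCc6ccccc6 | intermediate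
30 | erythro cis-epoxy alcohol (2S,3R,4R) | c1ccccc1COc3c(OCc6ccccc6)c(O[Si](C)(C)C(C)(C)C)c([C@@H](O)[C@H]8O[C@H]8c7ccc(OCc6ccccc6)cc7)cc3[C@H]4c5ccc(OCc6ccccc6)c(OCc6ccccc6)c5O[C@H](c5ccc(OCc6ccccc6)c(OCc6ccccc6)c5)[C@@H]4OCc6ccccc6 | intermediate
31 | erythro cis-epoxy alcohol with O8a–H free (2S,3R,4R) (not isolated) | c1ccccc1COc3c(OCc6ccccc6)c(O)c([C@@H](O)[C@H]8O[C@H]8c7ccc(OCc6ccccc6)cc7)cc3[C@H]4c5ccc(OCc6ccccc6)c(OCc6ccccc6)c5O[C@H](c5ccc(OCc6ccccc6)c(OCc6ccccc6)c5)[C@@H]4OCc6ccccc6 | intermediate
32 | octabenzyl ether of the target, ring C (2R,3R,4R) all-cis | c1ccccc1COc3c(OCc6ccccc6)c2O[C@H](c7ccc(OCc6ccccc6)cc7)[C@H](O)[C@H](O)c2cc3[C@H]4c5ccc(OCc6ccccc6)c(OCc6ccccc6)c5O[C@H](c5ccc(OCc6ccccc6)c(OCc6ccccc6)c5)[C@@H]4OCc6ccccc6 | intermediate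
33 | CNP0174688.1, (2R,3R,4R)-flavan-3,4-diol joined C6–C4' to the (2'R,3'R,4'S)-flavan-3'-ol | Oc1ccc([C@H]2Oc3c(cc([C@H]4c5ccc(O)c(O)c5O[C@H](c5ccc(O)c(O)c5)[C@@H]4O)c(O)c3O)[C@@H](O)[C@H]2O)cc1 | target

Total step count: 24. Longest linear sequence: 21 steps (1–3, 6–16, 18–24).

**Steps most likely to fail**

Step 11. The two diastereotopic phenols may not be told apart well enough. The C2'–O bond may also ionise ahead of C–O bond formation, which would erode the inversion at C2'.
- The fallback moves the choice of aryl group from the transition state to a separable pair of compounds and uses only known operations.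
- From 14, one equivalent of buffered TBAF at low temperature should remove a single silyl group. Because the aryl groups are diastereotopic, this should give two separable compounds: the (4'R)-mono-phenol mono-TBS epoxide F1 and its C4' epimer F2.
- The C4' epimer F2 is re-silylated (TBSCl, imidazole) to 14 and recycled.
- The mono-phenol F1 has only one nucleophile, placed behind the C2'–O bond. Its CSA-catalysed closure is therefore the ordinary 6-endo phenol/aryl-epoxide synthesis of a flavan-3-ol and should give the 7-O-TBS ether of the key-step product F3.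
- TBAF then brings the route back at 16.

Step 9. Three things may go wrong:
- The stepwise oxygen transfer may leak to the trans-epoxide through rotation in the benzylic radical.
- The metal-oxo species may abstract the doubly benzylic C4'–H.
- The hindered alkene may turn over slowly with poor facial selectivity.

The fallback sets out from 13 and replaces the metal-oxo chemistry by concerted oxygen transfer from a chiral dioxirane (Shi-type epoxidation). It uses a carbohydrate-derived spiro-oxazolidinone ketone of the kind developed for cis-alkenes conjugated to an aryl group, in the enantiomeric series that gives the (2'S,3'R)-epoxide. The oxidant is KHSO5 in K2CO3 buffer with dimethoxyethane/dimethoxymethane/water at −10 °C. A concerted spiro transition state cannot scramble the alkene geometry, and the basic buffer suits the acid-labile epoxide. The route is rejoined at 14 and no new compound arises (F0).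

Step 24. The benzylic C4–O bond may be hydrogenolysed, or it may ionise on the catalyst once O7–H is free, before the slow C3' alkyl benzyl ether is gone.
- The fallback removes the benzyl groups at the ketone oxidation level and sets out from 29.
- Buffered TBAF frees O8a–H to give the phenolic cis-epoxy ketone F4.
- F4 closes under CSA catalysis by attack at benzylic C2 with inversion, the classical cyclisation of a 2'-hydroxychalcone epoxide to a dihydroflavonol. This should give the (2R,3S)-2,3-cis-dihydroflavonol octabenzyl ether F5.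
- Hydrogenolysis (H2, Pd(OH)2/C) meets no benzylic alcohol at this stage, since the C4 ketone conjugated to O1 and O7 is inert. It should give the free phenolic 2,3-cis-dihydroflavonol F6.
- NaBH4 in ethanol at 0 °C, the classical reduction of dihydroflavonols to flavan-3,4-diols, should add hydride axially from the face opposite the axial O3. The route is rejoined at 33.

**Further compounds**
F1 | step 11 | (4'R)-mono-phenol mono-TBS cis-epoxide (free phenol on the future ring D) | CC(C)(C)[Si](C)(C)Oc3c(OCc6ccccc6)c(OCc6ccccc6)ccc3[C@@H](c5ccc(OCc6ccccc6)c(OCc6ccccc6)c5O)[C@H]9O[C@H]9c4ccc(OCc6ccccc6)c(OCc6ccccc6)c4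
F2 | step 11 | C4' epimer of F1 | CC(C)(C)[Si](C)(C)Oc3c(OCc6ccccc6)c(OCc6ccccc6)ccc3[C@H](c5ccc(OCc6ccccc6)c(OCc6ccccc6)c5O)[C@H]9O[C@H]9c4ccc(OCc6ccccc6)c(OCc6ccccc6)c4
F3 | step 11 | 7-O-TBS ether of 16 | CC(C)(C)[Si](C)(C)Oc3c(OCc6ccccc6)c(OCc6ccccc6)ccc3[C@H]4c5ccc(OCc6ccccc6)c(OCc6ccccc6)c5O[C@H](c5ccc(OCc6ccccc6)c(OCc6ccccc6)c5)[C@@H]4O
F0 | step 9 | none | none
F4 | step 24 | phenolic cis-epoxy ketone (2S,3S) | c1ccccc1COc3c(OCc6ccccc6)c(O)c(C(=O)[C@H]8O[C@H]8c7ccc(OCc6ccccc6)cc7)cc3[C@H]4c5ccc(OCc6ccccc6)c(OCc6ccccc6)c5O[C@H](c5ccc(OCc6ccccc6)c(OCc6ccccc6)c5)[C@@H]4OCc6ccccc6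
F5 | step 24 | (2R,3S)-2,3-cis-dihydroflavonol octabenzyl ether | c1ccccc1COc3c(OCc6ccccc6)c2O[C@H](c7ccc(OCc6ccccc6)cc7)[C@H](O)C(=O)c2cc3[C@H]4c5ccc(OCc6ccccc6)c(OCc6ccccc6)c5O[C@H](c5ccc(OCc6ccccc6)c(OCc6ccccc6)c5)[C@@H]4OCc6ccccc6
F6 | step 24 | free phenolic (2R,3S)-2,3-cis-dihydroflavonol | Oc3c(O)c2O[C@H](c7ccc(O)cc7)[C@H](O)C(=O)c2cc3[C@H]4c5ccc(O)c(O)c5O[C@H](c5ccc(O)c(O)c5)[C@@H]4O
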